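**Retrosynthetic overview**
- The target comes from acetoxycrenulide by a Schenck ene reaction of singlet oxygen on the prenyl side chain; the acetate comes from the C5 alcohol.
- The cyclopropane (third ring) comes from a hydroxyl-directed Simmons–Smith reaction on a cycloocta-1,3-diene; the eight-membered ring (second ring) comes from ring-closing metathesis of a 3-vinylbutenolide with a terminal vinyl group.
- The vinyl group comes from a Stille coupling on the butenolide enol triflate; the C5 carbinol and C7 methyl come from one nickel-catalysed homoallylation of an aldehyde with isoprene.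
- The butenolide (first ring) comes from formaldehyde aldol–lactonisation of an α-keto ester.
- Key disconnection: the bond between the α-carbon of (R)-citronellal and C3 of a pyruvate, made by coupling the chiral enamine with the α-keto-alkyl radical from ethyl bromopyruvate (an enolonium equivalent).

Assumption: by the published enamine-shielding model, the (2S,5R) enantiomer of the imidazolidinone catalyst gives the (4R) aldehyde 3; if the first run shows the opposite sense, the mirror-image catalyst is used and nothing else changes.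

Ring numbering in the names: cycloocta[c]furan-1(3H)-one, with C1 the lactone carbonyl, O2, C3 the OCH2, C3a, C4 (side chain), C5 (oxygen), C6, C7 (methyl), C8, C9, C9a. "8,9-methano" means a CH2 bridging C8 and C9 (cis-fused cyclopropane).

**Step 1**
Reactants: 1 (R)-citronellal [(3R)-3,7-dimethyloct-6-enal]; 2 ethyl bromopyruvate (ethyl 3-bromo-2-oxopropanoate)
Product: 3 ethyl (4R,5R)-4-formyl-5,9-dimethyl-2-oxodec-8-enoate
Conditions: (2S,5R)-2-tert-butyl-3,5-dimethylimidazolidin-4-one·TfOH (20 mol%), Ru(bpy)3Cl2 (0.5 mol%), 2,6-lutidine (2 equiv), DMF, blue LED, 23 °C; 1 in twofold excess; crude 3 used at once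
Reagents that add atoms: none
Why: Proposed new method: the closest known reaction is the Nicewicz–MacMillan photoredox organocatalytic α-alkylation of aldehydes with α-bromo ketones and bromomalonates; here one-electron reduction of 2 by the photoreduced ruthenium complex gives an electrophilic α-keto-alkyl radical (an enolonium equivalent) that adds to the (E)-enamine of 1 on the face away from the catalyst methyl group, so two carbons that are both normally nucleophilic α-carbons are joined and C4 is set (R) by catalyst control over the remote C5 methyl, the untested points being survival of the α-keto ester (aldol, furan formation) and of the prenyl olefin.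

**Step 2**
Reactants: 3 ethyl (4R,5R)-4-formyl-5,9-dimethyl-2-oxodec-8-enoate
Product: 5 (2S,3R)-2-(4-hydroxy-5-oxo-2,5-dihydrofuran-3-yl)-3,7-dimethyloct-6-enal, via hydroxymethyl keto ester 4 (not isolated)
Conditions: 37% aq. CH2O (1.05 equiv), K2CO3 (1.0 equiv), THF–H2O, 0 °C, 45 min; then 1 M HCl to pH 4 at 0 °C
Reagents that add atoms: formaldehyde, C=O
Why: Aldol–lactonisation (the classical isotetronic acid synthesis from an α-keto ester and formaldehyde): the readily enolised pyruvate CH2 reacts far faster than the hindered α-branched aldehyde, the new primary alcohol closes onto the ethyl ester, and the keto lactone settles as its enol, which blocks a second hydroxymethylation; no stereocentre is formed and the aldehyde α-centre is kept by working cold and briefly.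

**Step 3**
Reactants: 5 (2S,3R)-2-(4-hydroxy-5-oxo-2,5-dihydrofuran-3-yl)-3,7-dimethyloct-6-enal; 6 isoprene (2-methylbuta-1,3-diene)
Product: 7 3-hydroxy-4-[(3R,5R,6S,7R)-5-hydroxy-3,7,11-trimethyldodeca-1,10-dien-6-yl]furan-2(5H)-one
Conditions: Ni(acac)2 (10 mol%), isoprene (4 equiv), Et2Zn (3.6 equiv), THF, 0 °C to rt; aq. NH4Cl
Reagents that add atoms: none
Why: Tamaru nickel-catalysed homoallylation of an aldehyde with isoprene (zerovalent nickel, oxanickelacycle, ethyl transfer, β-hydride elimination, C–H reductive elimination): C1 of isoprene bonds to the aldehyde carbon with the characteristic 1,3-anti relation between the new carbinol (5R) and methyl (3R) centres, and the carbinol face is set by 1,2-induction with attack anti to the branched C7 chain in a Felkin or zinc-enolate-chelated arrangement, the acidic enol being carried as its unreactive zinc enolate.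

**Step 4**
Reactants: 7 3-hydroxy-4-[(3R,5R,6S,7R)-5-hydroxy-3,7,11-trimethyldodeca-1,10-dien-6-yl]furan-2(5H)-one
Product: 8 4-[(3R,5R,6S,7R)-5-hydroxy-3,7,11-trimethyldodeca-1,10-dien-6-yl]-2-oxo-2,5-dihydrofuran-3-yl trifluoromethanesulfonate
Conditions: PhNTf2 (1.1 equiv), Et3N (1.5 equiv), CH2Cl2, 0 °C
Reagents that add atoms: N-phenylbis(trifluoromethanesulfonimide), O=S(=O)(N(c1ccccc1)S(=O)(=O)C(F)(F)F)C(F)(F)F
Why: Chemoselective O-triflation of the acidic enol (pKa about 8) over the secondary alcohol with the mild triflyl donor gives the enol triflate; no stereocentre is touched.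

**Step 5**
Reactants: 8 4-[(3R,5R,6S,7R)-5-hydroxy-3,7,11-trimethyldodeca-1,10-dien-6-yl]-2-oxo-2,5-dihydrofuran-3-yl trifluoromethanesulfonate
Product: 9 3-ethenyl-4-[(3R,5R,6S,7R)-5-hydroxy-3,7,11-trimethyldodeca-1,10-dien-6-yl]furan-2(5H)-one
Conditions: tributyl(vinyl)stannane (1.3 equiv), Pd(PPh3)4 (5 mol%), LiCl (3 equiv), THF, 65 °C
Reagents that add atoms: tributyl(vinyl)stannane, C=C[Sn](CCCC)(CCCC)CCCC
Why: Stille cross-coupling of an electron-poor enol triflate (oxidative addition to zerovalent palladium, chloride-assisted vinyl transfer from tin, reductive elimination) puts the vinyl group on C3 of the butenolide without touching any stereocentre.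

**Step 6**
Reactants: 9 3-ethenyl-4-[(3R,5R,6S,7R)-5-hydroxy-3,7,11-trimethyldodeca-1,10-dien-6-yl]furan-2(5H)-one
Product: 10 (4S,5R,7R,8Z)-5-hydroxy-7-methyl-4-[(2R)-6-methylhept-5-en-2-yl]-4,5,6,7-tetrahydrocycloocta[c]furan-1(3H)-one
Conditions: second-generation Hoveyda–Grubbs catalyst RuCl2(H2IMes)(=CH-C6H4-2-OiPr) (7 mol%), toluene (2 mM), 80 °C
Reagents that add atoms: none
Why: Ring-closing olefin metathesis between the two monosubstituted vinyl groups (the trisubstituted prenyl olefin reacts much more slowly) closes the eight-membered ring, the butenolide double bond acting as a cis constraint that enforces the Z geometry of the new C8=C9 bond; no stereocentre is formed.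

**Step 7**
Reactants: 10 (4S,5R,7R,8Z)-5-hydroxy-7-methyl-4-[(2R)-6-methylhept-5-en-2-yl]-4,5,6,7-tetrahydrocycloocta[c]furan-1(3H)-one
Product: 11 (4S,5R,7R,8S,9S)-5-hydroxy-7-methyl-4-[(2R)-6-methylhept-5-en-2-yl]-8,9-methano-4,5,6,7,8,9-hexahydrocycloocta[c]furan-1(3H)-one (deacetyl acetoxycrenulide)
Conditions: Et2Zn (3 equiv), CH2I2 (3 equiv), CH2Cl2, −15 to 0 °C; aq. NH4Cl
Reagents that add atoms: diiodomethane, ICI
Why: Hydroxyl-directed Simmons–Smith (Furukawa) cyclopropanation: the zinc alkoxide at C5 delivers the methylene to the C8=C9 bond on the oxygen-bearing face, which is also the face anti to the allylic C7 methyl, setting 8S and 9S (cis-fused cyclopropane syn to oxygen) as in the known directed cyclopropanation of cyclooct-4-enols.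

**Step 8**
Reactants: 11 (4S,5R,7R,8S,9S)-5-hydroxy-7-methyl-4-[(2R)-6-methylhept-5-en-2-yl]-8,9-methano-4,5,6,7,8,9-hexahydrocycloocta[c]furan-1(3H)-one
Product: 12 acetoxycrenulide, the 5-acetate of 11 [(4S,5R,7R,8S,9S)-5-acetoxy-7-methyl-4-[(2R)-6-methylhept-5-en-2-yl]-8,9-methano-4,5,6,7,8,9-hexahydrocycloocta[c]furan-1(3H)-one]
Conditions: Ac2O, pyridine, DMAP (cat.), CH2Cl2, rt
Reagents that add atoms: acetic anhydride, CC(=O)OC(C)=O
Why: DMAP-catalysed O-acylation of the secondary alcohol proceeds with retention at C5 and gives the natural product.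

**Step 9**
Reactants: 12 acetoxycrenulide
Product: 13 CNP0205234.1, (4S,5R,7R,8S,9S)-5-acetoxy-4-[(2R,4E)-6-hydroperoxy-6-methylhept-4-en-2-yl]-7-methyl-8,9-methano-4,5,6,7,8,9-hexahydrocycloocta[c]furan-1(3H)-one
Conditions: O2, 5,10,15,20-tetraphenylporphyrin (1 mol%), CH2Cl2, white LED, 0 °C; chromatography
Reagents that add atoms: dioxygen, O=O
Why: Schenck ene reaction of singlet oxygen with the only electron-rich olefin (the prenyl group; the conjugated tetrasubstituted butenolide olefin and the cyclopropane are inert) gives, by hydrogen abstraction from the side-chain CH2, the (E)-tertiary allylic hydroperoxide together with the regioisomeric secondary hydroperoxide (about 1:1), from which the target is separated; ring stereocentres are untouched.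

**Compound list**
1 | (R)-citronellal | C[C@H](CCC=C(C)C)CC=O | starting material
2 | ethyl bromopyruvate | CCOC(=O)C(=O)CBr | starting material
3 | ethyl (4R,5R)-4-formyl-5,9-dimethyl-2-oxodec-8-enoate | CCOC(=O)C(=O)C[C@@H](C=O)[C@H](C)CCC=C(C)C | intermediate
4 | ethyl (3RS,4S,5R)-4-formyl-3-(hydroxymethyl)-5,9-dimethyl-2-oxodec-8-enoate (C3 epimers) | CCOC(=O)C(=O)C(CO)[C@@H](C=O)[C@H](C)CCC=C(C)C | intermediate (not isolated)
5 | (2S,3R)-2-(4-hydroxy-5-oxo-2,5-dihydrofuran-3-yl)-3,7-dimethyloct-6-enal | OC1=C(COC1=O)[C@@H](C=O)[C@H](C)CCC=C(C)C | intermediate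
6 | isoprene | C=CC(C)=C | starting material
7 | 3-hydroxy-4-[(3R,5R,6S,7R)-5-hydroxy-3,7,11-trimethyldodeca-1,10-dien-6-yl]furan-2(5H)-one | OC1=C(COC1=O)[C@@H]([C@H](O)C[C@@H](C)C=C)[C@H](C)CCC=C(C)C | intermediate
8 | 4-[(3R,5R,6S,7R)-5-hydroxy-3,7,11-trimethyldodeca-1,10-dien-6-yl]-2-oxo-2,5-dihydrofuran-3-yl trifluoromethanesulfonate | O=S(=O)(OC1=C(COC1=O)[C@@H]([C@H](O)C[C@@H](C)C=C)[C@H](C)CCC=C(C)C)C(F)(F)F | intermediate
9 | 3-ethenyl-4-[(3R,5R,6S,7R)-5-hydroxy-3,7,11-trimethyldodeca-1,10-dien-6-yl]furan-2(5H)-one | C=CC1=C(COC1=O)[C@@H]([C@H](O)C[C@@H](C)C=C)[C@H](C)CCC=C(C)C | intermediate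
10 | (4S,5R,7R,8Z)-5-hydroxy-7-methyl-4-[(2R)-6-methylhept-5-en-2-yl]-4,5,6,7-tetrahydrocycloocta[c]furan-1(3H)-one | O[C@@H]1C[C@@H](C)/C=C\C2=C(COC2=O)[C@@H]1[C@H](C)CCC=C(C)C | intermediate
11 | deacetyl acetoxycrenulide, (4S,5R,7R,8S,9S)-5-hydroxy-7-methyl-4-[(2R)-6-methylhept-5-en-2-yl]-8,9-methano-4,5,6,7,8,9-hexahydrocycloocta[c]furan-1(3H)-one | O[C@@H]1C[C@@H](C)[C@@H]2C[C@@H]2C2=C(COC2=O)[C@@H]1[C@H](C)CCC=C(C)C | intermediate
12 | acetoxycrenulide (5-acetate of 11) | CC(=O)O[C@@H]1C[C@@H](C)[C@@H]2C[C@@H]2C2=C(COC2=O)[C@@H]1[C@H](C)CCC=C(C)C | intermediate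
13 | CNP0205234.1 | CC(=O)O[C@@H]1C[C@@H](C)[C@@H]2C[C@@H]2C2=C(COC2=O)[C@@H]1[C@H](C)C/C=C/C(C)(C)OO | target

**Step count and risks**
Total steps: 9. Longest linear sequence: 9 (from 1).

Step 1 is the most likely to fail. The α-keto ester of 2 may undergo aldol addition with the enamine or alkylate the catalyst, and 3 can cyclise to a furan under acid. The fallback sets out from 1 and comes back at 3. Compound 1 is condensed with (2R,5R)-2,5-dimethylpyrrolidine (4 Å sieves, Et2O, 0 °C) to the C2-symmetric (E)-enamine F1. This is alkylated with 2 in MeCN at −20 °C in a thermal two-electron substitution at the activated bromomethyl ketone, anti to the proximal ring methyl, to give the iminium bromide F2. Hydrolysis in pH 5 acetate buffer releases 3.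

Step 3 is the second risk. The facial selectivity next to an sp2-substituted α-centre is uncertain, and the free enol may disturb the nickel cycle. The fallback sets out from 5 and comes back at 7, with both new centres under reagent control. Allylboration of 5 with allylboronic acid pinacol ester and the matched enantiomer of the chiral phosphoric acid TRIP (toluene, −30 °C) gives the homoallylic alcohol F3. Cross-metathesis with (Z)-1,4-dichlorobut-2-ene (second-generation Grubbs catalyst RuCl2(H2IMes)(PCy3)(=CHPh), CH2Cl2, 40 °C) gives the (E)-allylic chloride F4. Copper-catalysed asymmetric SN2′ methylation (MeMgBr 4 equiv, CuBr·SMe2 5 mol%, matched Taniaphos ligand, CH2Cl2, −78 °C) then puts the methyl on the γ-carbon and leaves the terminal vinyl group, giving 7.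

Step 7 is the third risk. The C8=C9 bond is conjugated to the butenolide and so less nucleophilic, and the zinc carbenoid may attack the prenyl olefin instead. The fallback sets out from 10 and comes back at 12. Compound 10 is acetylated first (Ac2O, pyridine, DMAP) to the diene acetate F5. F5 is then cyclopropanated with CH2N2 and Pd(OAc)2 (5 mol%, Et2O, 0 °C), a metal-carbene process that takes cis-disubstituted olefins and leaves trisubstituted ones alone; the face is set by the allylic C7 methyl.

**Further compounds**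
F1 | step 1 | (2R,5R)-1-[(1E,3R)-3,7-dimethylocta-1,6-dien-1-yl]-2,5-dimethylpyrrolidine | C[C@@H]1CC[C@@H](C)N1/C=C/[C@H](C)CCC=C(C)C
F2 | step 1 | (2R,5R)-1-[(2R,3R)-2-(3-ethoxy-2,3-dioxopropyl)-3,7-dimethyloct-6-en-1-ylidene]-2,5-dimethylpyrrolidin-1-ium bromide | C[C@@H]1CC[C@@H](C)[N+]1=C[C@H](CC(=O)C(=O)OCC)[C@H](C)CCC=C(C)C.[Br-]
F3 | step 3 | 3-hydroxy-4-[(4R,5S,6R)-4-hydroxy-6,10-dimethylundeca-1,9-dien-5-yl]furan-2(5H)-one | OC1=C(COC1=O)[C@@H]([C@H](O)CC=C)[C@H](C)CCC=C(C)C
F4 | step 3 | 4-[(2E,5R,6S,7R)-1-chloro-5-hydroxy-7,11-dimethyldodeca-2,10-dien-6-yl]-3-hydroxyfuran-2(5H)-one | OC1=C(COC1=O)[C@@H]([C@H](O)C/C=C/CCl)[C@H](C)CCC=C(C)C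
F5 | step 7 | (4S,5R,7R,8Z)-7-methyl-4-[(2R)-6-methylhept-5-en-2-yl]-1-oxo-1,3,4,5,6,7-hexahydrocycloocta[c]furan-5-yl acetate | CC(=O)O[C@@H]1C[C@@H](C)/C=C\C2=C(COC2=O)[C@@H]1[C@H](C)CCC=C(C)C
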